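The pitfall in planning from theta's target reading was that target trailed what had been consumed. At the last theta reading target stood at 12.7%, less than the 27.1% of starting material gone. So I chose the next temperature from the starting material. The choice lay between noon at 115 °C and autumn at 100 °C, each for 4.0 h with 2.0 mM of free catalyst.

| setting | theta | eta | zeta | noon | autumn |
|---|---|---|---|---|---|
| starting material | 0.31 M | 1.2 M | 0.62 M | 0.62 M | 0.62 M |
| partner | 0.744 M | 0.744 M | 0.744 M | 0.744 M | 0.744 M |
| free catalyst | 2 mM | 2 mM | 1 mM | 2.0 mM | 2.0 mM |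
| second catalyst | 8.7 mM | 8.7 mM | 8.7 mM | 8.7 mM | 8.7 mM |
| temperature | 95 °C | 108 °C | 95 °C | 115 °C | 100 °C |
| remark | run made earlier | run made earlier | run made earlier |  |  |
| time |  |  |  | 4.0 h | 4.0 h |

| run | time / h | target / % | open intermediate / % | starting material / % | over-reaction product / % |
|---|---|---|---|---|---|
| theta | 0.333 | 0 | 2.2 | 97.0 | 0 |
| theta | 0.500 | 0.3 | 3.6 | 95.9 | 0.4 |
| theta | 0.833 | 1.4 | 6.0 | 93.5 | 0.1 |
| theta | 1.33 | 2.5 | 7.5 | 90.2 | 0.4 |
| theta | 2.50 | 6.1 | 11.4 | 82.1 | 0 |
| theta | 4.00 | 12.7 | 13.4 | 72.9 | 0.9 |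
| eta | 0.667 | 3.0 | 8.5 | 88.5 | 0.2 |
| eta | 1.33 | 9.0 | 11.9 | 78.6 | 0.2 |
| eta | 2.00 | 15.8 | 12.6 | 70.1 | 0.9 |
| eta | 2.50 | 21.1 | 13.0 | 64.3 | 0.6 |
| eta | 3.00 | 25.6 | 12.4 | 59.5 | 2.3 |
| eta | 4.00 | 33.7 | 11.9 | 49.6 | 3.0 |
| zeta | 0.333 | 0 | 1.3 | 98.7 | 0 |
| zeta | 0.667 | 0.5 | 2.7 | 97.1 | 0 |
| zeta | 1.00 | 0.7 | 2.9 | 95.7 | 0 |
| zeta | 2.00 | 2.1 | 5.4 | 92.4 | 0 |
| zeta | 4.00 | 6.6 | 7.5 | 84.8 | 0 |

(scatter of a reading: 0.3 percentage points)



1. which of these there is most of at the end, counted by the starting material in it, noon (open intermediate / starting material / target / over-reaction product)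
2. which of these there is most of at the end, counted by the starting material in it, autumn (open intermediate / starting material / target / over-reaction product)
3. amount of the one of these that there is most of at the end, in percent of the starting material charged, noon
4. amount of the one of these that there is most of at the end, in percent of the starting material charged, autumn

Theta's last reading gave 0.0790 h⁻¹ for k_L, the natural log of charged over remaining starting material, divided by time. Zeta had twice the starting material and half the free catalyst, and its k_L of 0.0412 h⁻¹ was about half of theta's. Two settings differed there, so it was my assumption that k_L is a pseudo-first-order constant that follows free catalyst and not the charge. Eta, at 108 °C, gave 0.175 h⁻¹, and the two temperatures gave an activation energy E of 71.5 kJ mol⁻¹.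

That put k_L at 0.108 h⁻¹ for autumn and 0.263 h⁻¹ for noon. Starting material left was then 64.9% in autumn and 34.9% in noon. My reckoned loss for autumn was 35.1%, less than it kept, so I expected starting material to lead there. My reckoned loss for noon was 65.1%. Taking off eta's last open intermediate and over-reaction product left about 50.2% of target, more than noon's starting material. So I took noon as the run to charge for target.

The forecast, holding that “Starting-material decay is close to first order”, named target at 47% for noon, below my rougher figure, and starting material at 65% for autumn. The flasks gave target at 47.1% in noon and starting material at 64.9% in autumn.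

    starting material + free catalyst ⇌ free catalyst + open intermediate (K = 2.60, k = 57.0 M⁻¹ h⁻¹, Ea = 74.0 kJ mol⁻¹, ΔH = −45.0 kJ mol⁻¹)
    second catalyst + open intermediate ⇌ catalyst intermediate (K = 5.90 M⁻¹, k = 87.0 M⁻¹ h⁻¹, Ea = 83.0 kJ mol⁻¹, ΔH = −44.0 kJ mol⁻¹)
    partner + catalyst intermediate → second catalyst + target (k = 290 M⁻¹ h⁻¹, Ea = 59.0 kJ mol⁻¹)
    second catalyst ⇌ dormant form (K = 0.300, k = 0.900 h⁻¹, Ea = 119 kJ mol⁻¹, ΔH = −36.0 kJ mol⁻¹)
    second catalyst → spent catalyst (k = 9.30 × 10⁻⁴ h⁻¹, Ea = 130 kJ mol⁻¹)
    partner + free catalyst + target → free catalyst + over-reaction product (k = 34.0 M⁻² h⁻¹, Ea = 76.0 kJ mol⁻¹)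
    (constants at 100 °C)

Noon kept 36.3% of its starting material, against my 34.9%. The temperature is the main reason for the gap to autumn: noon held 36.3%, and a flask like it kept at 100 °C held 64.9%. Carried to 6.0 h, k_L from theta with E leaves 20.6%, and noon left that long held 22.5%.

All runs were generated by integration for substances that don't exist.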